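**Retrosynthetic overview**

1. The target has no stereocentre. It is released last by methanolysis of an O5 pivalate; before that ring C, the only ring made, is closed through O8a by cyclodehydration of an open 2-methoxy-1,3-diketone.
2. The diketone is cut at both bonds to C4. C4 is a lone carbonyl carbon between C4a of ring A and the methoxy-bearing C3, so it is brought in as CO between ring A iodide 6 and the enolate carbon of B-ring ketone 14 (C4a–C4 and C4–C3 in one palladium-catalysed step, no ring closed).
3. Feature relied on: ring A is a 2-methoxyphloroglucinol whose mirror plane runs through C8–OMe and C5–O5, and O5 is its only hydroxyl oxygen on that plane. With O5 alone acylated and O7/O8a carrying identical silyl groups, the two free ring carbons are equivalent, any mono-iodination marks C4a, and only O8a can later close the pyranone (8-methoxy, not 6-methoxy, isomer).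
4. Iodide 6 comes from 2-methoxyresorcinol by silylation, sterically directed C–H borylation/oxidation at the future C5, pivaloylation and iodination. Ketone 14 comes from 4-bromophenol, prenyl bromide and the Weinreb amide made from methoxyacetyl chloride.
5. Ring order: rings A and B are bought; ring C is formed in step 9.

Key step: step 8

Remark: diketones 16 and 17 carry one enolisable methine stereocentre and are handled as racemates; it becomes sp2 C3 on ring closure. Flavone numbering (C2 to C8a, O5, O7, O8a) is used for positions throughout.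

**Route**

Step 1
Reactants: 1 2-methoxyresorcinol (2-methoxybenzene-1,3-diol)
Product: 2 1,3-bis(tert-butyldimethylsilyloxy)-2-methoxybenzene
Conditions: TBSCl (2.3 equiv), imidazole (3 equiv), DMF, 0 °C to rt
Reagents that add atoms: tert-butyldimethylsilyl chloride, CC(C)(C)[Si](C)(C)Cl
Why: Imidazole-promoted O-silylation of phenols; the two hydroxyls are equivalent, so exhaustive silylation should give a single product.

Step 2
Reactants: 2 1,3-bis(tert-butyldimethylsilyloxy)-2-methoxybenzene
Product: 4 3,5-bis(tert-butyldimethylsilyloxy)-4-methoxyphenol, via aryl pinacol boronate 3 (not isolated)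
Conditions: [Ir(OMe)(1,5-cyclooctadiene)]2 (1.5 mol %), 4,4'-di-tert-butyl-2,2'-bipyridine (3 mol %), B2pin2 (1.0 equiv), THF, 80 °C; then Oxone (2KHSO5·KHSO4·K2SO4), acetone–H2O, rt, 10 min
Reagents that add atoms: bis(pinacolato)diboron, CC1(C)OB(OC1(C)C)B1OC(C)(C)C(C)(C)O1 (its boron stays only in intermediate 3); potassium peroxymonosulfate (the oxidant in Oxone), [K+].[O-]S(=O)(=O)OO (gives the phenol oxygen)
Why: Iridium-catalysed aromatic C–H borylation is sterically governed and should take the only C–H without an ortho substituent (para to the methoxy group), and peroxymonosulfate oxidation of the aryl boronate then gives the phenol in the same flask (one-pot borylation–oxidation), the aryl silyl ethers tolerating the brief oxidation.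

Step 3
Reactants: 4 3,5-bis(tert-butyldimethylsilyloxy)-4-methoxyphenol
Product: 5 3,5-bis(tert-butyldimethylsilyloxy)-4-methoxyphenyl pivalate
Conditions: PivCl (1.3 equiv), Et3N (2 equiv), DMAP (5 mol %), CH2Cl2, 0 °C to rt
Reagents that add atoms: pivaloyl chloride, CC(C)(C)C(=O)Cl
Why: DMAP-catalysed O-acylation of the only free phenol, which has no ortho substituent, caps the one hydroxyl oxygen on the mirror plane (the future O5).

Step 4
Reactants: 5 3,5-bis(tert-butyldimethylsilyloxy)-4-methoxyphenyl pivalate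
Product: 6 3,5-bis(tert-butyldimethylsilyloxy)-2-iodo-4-methoxyphenyl pivalate
Conditions: NIS (1.05 equiv), TFA (10 mol %), MeCN, 0 °C to rt, dark
Reagents that add atoms: N-iodosuccinimide, O=C1CCC(=O)N1I
Why: Electrophilic aromatic iodination; the two free positions are mirror-equivalent and each is ortho and para to a silyloxy donor, so mono-iodination can give only 6, and the first iodine hinders and deactivates against a second.

Step 5
Reactants: 7 4-bromophenol; 8 1-bromo-3-methylbut-2-ene (prenyl bromide)
Product: 9 1-bromo-4-(3-methylbut-2-enyloxy)benzene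
Conditions: K2CO3 (1.5 equiv), acetone, reflux
Reagents that add atoms: none
Why: Williamson ether synthesis, SN2 O-alkylation of the phenoxide at the primary allylic bromide.

Step 6
Reactants: 10 methoxyacetyl chloride; 11 N,O-dimethylhydroxylamine hydrochloride
Product: 12 N,2-dimethoxy-N-methylacetamide
Conditions: Et3N (2.2 equiv), CH2Cl2, 0 °C to rt
Reagents that add atoms: none
Why: N-acylation of the hydroxylamine by the acid chloride gives the Weinreb amide.

Step 7
Reactants: 9 1-bromo-4-(3-methylbut-2-enyloxy)benzene; 12 N,2-dimethoxy-N-methylacetamide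
Product: 14 2-methoxy-1-[4-(3-methylbut-2-enyloxy)phenyl]ethanone, via arylmagnesium bromide 13 (not isolated)
Conditions: Mg, THF, 45 °C; then 12, THF, 0 °C; cold 1 M HCl
Reagents that add atoms: magnesium, [Mg] (stays only in intermediate 13)
Why: Grignard formation followed by Weinreb ketone synthesis; the chelated tetrahedral adduct should stop at the ketone stage, and the aryl prenyl ether is inert to the arylmagnesium species.

Step 8
Reactants: 6 3,5-bis(tert-butyldimethylsilyloxy)-2-iodo-4-methoxyphenyl pivalate (1.15 equiv); 15 carbon monoxide; 14 2-methoxy-1-[4-(3-methylbut-2-enyloxy)phenyl]ethanone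
Product: 16 3,5-bis(tert-butyldimethylsilyloxy)-4-methoxy-2-{2-methoxy-3-[4-(3-methylbut-2-enyloxy)phenyl]-3-oxopropanoyl}phenyl pivalate (racemic)
Conditions: Pd(dba)2 (5 mol %), Xantphos (6 mol %), K3PO4 (3 equiv), CO (5 bar), 1,4-dioxane, 80 °C; aq. citric acid work-up
Reagents that add atoms: none
Why: Oxidative addition of the C–I bond of 6 to zerovalent palladium–Xantphos, migratory insertion of CO to a 2,6-dioxygenated aroylpalladium iodide (divalent palladium), exchange of iodide for the phosphate-generated enolate of 14 and C–C reductive elimination should join C4a–C4 and C4–C3 in one operation; this is the known palladium-catalysed carbonylative α-arylation of ketones with aryl iodides to 1,3-diketones, applied here to an α-methoxy aryl ketone. No ring is closed, and the new methine centre arises racemic under no control, which is immaterial because it is enolisable and becomes the sp2 carbon C3 in step 9. Carbonylative rather than direct arylation is required: the two ortho oxygen substituents retard direct aryl–enolate reductive elimination, while the wide bite angle of Xantphos and 5 bar of CO favour the acyl pathway. Chemoselectivity at palladium is also required: the aryl iodide should add faster than the trisubstituted allyl aryl ether ionises, and 6 is kept in slight excess so that the catalyst is never left without iodide. The weak, insoluble base keeps the standing enolate concentration low, which should spare the aryl pivalate and aryl silyl ethers from acyl or silyl transfer. The position of the acyl group is fixed by the iodine, which sits between the O5 ester and a silyloxy group that becomes O8a.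

Step 9
Reactants: 16 3,5-bis(tert-butyldimethylsilyloxy)-4-methoxy-2-{2-methoxy-3-[4-(3-methylbut-2-enyloxy)phenyl]-3-oxopropanoyl}phenyl pivalate
Product: 18 7-hydroxy-3,8-dimethoxy-2-[4-(3-methylbut-2-enyloxy)phenyl]-4-oxo-4H-chromen-5-yl pivalate, via bis-phenol diketone 17 (not isolated)
Conditions: Bu4NF (2.2 equiv), AcOH (2.5 equiv), THF, 0 °C; then AcOH, 60 °C
Reagents that add atoms: none
Why: Acetic-acid-buffered fluoride cleaves both aryl silyl ethers without leaving phenoxide basic enough for retro-Claisen cleavage or pivaloyl loss; in warm acetic acid the only ortho hydroxyl (O8a, O5 still being an ester) should add to the B-ring carbonyl (6-exo-trig hemiketalisation) and the hemiketal lose water by acid-catalysed cyclodehydration to the 4-pyranone, the methine carbon becoming C3.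

Step 10
Reactants: 18 7-hydroxy-3,8-dimethoxy-2-[4-(3-methylbut-2-enyloxy)phenyl]-4-oxo-4H-chromen-5-yl pivalate
Product: 19 5,7-dihydroxy-3,8-dimethoxy-4'-prenyloxyflavone (5,7-dihydroxy-3,8-dimethoxy-2-[4-(3-methylbut-2-enyloxy)phenyl]-4H-chromen-4-one)
Conditions: K2CO3 (2 equiv), MeOH, rt; aq. NH4Cl
Reagents that add atoms: none
Why: Carbonate-mediated transesterification (methanolysis) of the aryl pivalate, whose phenoxide leaving group is stabilised by the peri carbonyl; the prenyl ether, methyl ethers and pyranone are inert to mild base.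

**Compound list**

1 | 2-methoxyresorcinol (2-methoxybenzene-1,3-diol) | COc1c(O)cccc1O | starting material
2 | 1,3-bis(tert-butyldimethylsilyloxy)-2-methoxybenzene | COc1c(O[Si](C)(C)C(C)(C)C)cccc1O[Si](C)(C)C(C)(C)C | intermediate
3 | 2-[3,5-bis(tert-butyldimethylsilyloxy)-4-methoxyphenyl]-4,4,5,5-tetramethyl-1,3,2-dioxaborolane | COc1c(O[Si](C)(C)C(C)(C)C)cc(B2OC(C)(C)C(C)(C)O2)cc1O[Si](C)(C)C(C)(C)C | intermediate
4 | 3,5-bis(tert-butyldimethylsilyloxy)-4-methoxyphenol | COc1c(O[Si](C)(C)C(C)(C)C)cc(O)cc1O[Si](C)(C)C(C)(C)C | intermediate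
5 | 3,5-bis(tert-butyldimethylsilyloxy)-4-methoxyphenyl pivalate | COc1c(O[Si](C)(C)C(C)(C)C)cc(OC(=O)C(C)(C)C)cc1O[Si](C)(C)C(C)(C)C | intermediate
6 | 3,5-bis(tert-butyldimethylsilyloxy)-2-iodo-4-methoxyphenyl pivalate | COc1c(O[Si](C)(C)C(C)(C)C)cc(OC(=O)C(C)(C)C)c(I)c1O[Si](C)(C)C(C)(C)C | intermediate
7 | 4-bromophenol | Oc1ccc(Br)cc1 | starting material
8 | 1-bromo-3-methylbut-2-ene (prenyl bromide) | CC(C)=CCBr | starting material
9 | 1-bromo-4-(3-methylbut-2-enyloxy)benzene | CC(C)=CCOc1ccc(Br)cc1 | intermediate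
10 | methoxyacetyl chloride | COCC(=O)Cl | starting material
11 | N,O-dimethylhydroxylamine hydrochloride | CNOC.Cl | starting material
12 | N,2-dimethoxy-N-methylacetamide | COCC(=O)N(C)OC | intermediate
13 | 4-(3-methylbut-2-enyloxy)phenylmagnesium bromide | CC(C)=CCOc1ccc([Mg]Br)cc1 | intermediate
14 | 2-methoxy-1-[4-(3-methylbut-2-enyloxy)phenyl]ethanone | COCC(=O)c1ccc(OCC=C(C)C)cc1 | intermediate
15 | carbon monoxide | [C-]#[O+] | starting material
16 | 3,5-bis(tert-butyldimethylsilyloxy)-4-methoxy-2-{2-methoxy-3-[4-(3-methylbut-2-enyloxy)phenyl]-3-oxopropanoyl}phenyl pivalate (racemic) | COc1c(O[Si](C)(C)C(C)(C)C)cc(OC(=O)C(C)(C)C)c(C(=O)C(OC)C(=O)c2ccc(OCC=C(C)C)cc2)c1O[Si](C)(C)C(C)(C)C | intermediate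
17 | 3,5-dihydroxy-4-methoxy-2-{2-methoxy-3-[4-(3-methylbut-2-enyloxy)phenyl]-3-oxopropanoyl}phenyl pivalate (racemic) | COc1c(O)cc(OC(=O)C(C)(C)C)c(C(=O)C(OC)C(=O)c2ccc(OCC=C(C)C)cc2)c1O | intermediate
18 | 7-hydroxy-3,8-dimethoxy-2-[4-(3-methylbut-2-enyloxy)phenyl]-4-oxo-4H-chromen-5-yl pivalate | COc1c(-c2ccc(OCC=C(C)C)cc2)oc2c(OC)c(O)cc(OC(=O)C(C)(C)C)c2c1=O | intermediate
19 | 5,7-dihydroxy-3,8-dimethoxy-4'-prenyloxyflavone | COc1c(-c2ccc(OCC=C(C)C)cc2)oc2c(OC)c(O)cc(O)c2c1=O | target

**Totals and risks**

Total step count: 10.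
Longest linear sequence: 7 steps (steps 1, 2, 3, 4, 8, 9, 10, from 2-methoxyresorcinol).

Steps most likely to fail:

Step 8. The doubly ortho-substituted arylpalladium species may take up CO or pass on the acyl group too slowly. Direct arylation, protodeiodination, base-induced transfer of the O5 pivaloyl group to the diketonate, or ionisation of the prenyl ether by zerovalent palladium could then take over. The fallback makes the same diketone without palladium and sets out from iodide 6. Iodine–magnesium exchange (iPrMgCl·LiCl, THF, −40 °C, kept cold so that the ortho ester is not attacked) should give [2,4-bis(tert-butyldimethylsilyloxy)-3-methoxy-6-(pivaloyloxy)phenyl]magnesium chloride F1. Trapping with DMF should give 3,5-bis(tert-butyldimethylsilyloxy)-2-formyl-4-methoxyphenyl pivalate F2. Ketone 14 is deprotonated with LiN(SiMe3)2 (THF, −78 °C) to the lithium (Z)-enolate of 2-methoxy-1-[4-(3-methylbut-2-enyloxy)phenyl]ethanone F3. Aldol addition of F3 to F2, quenched cold, should give 3,5-bis(tert-butyldimethylsilyloxy)-2-{1-hydroxy-2-methoxy-3-[4-(3-methylbut-2-enyloxy)phenyl]-3-oxopropyl}-4-methoxyphenyl pivalate F4 as a diastereomer mixture. Oxidation with Dess–Martin periodinane (CH2Cl2, rt) returns to the route at diketone 16.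

Step 4. Electrophilic substitution at a position flanked by two oxygen substituents on an ester-deactivated ring may be sluggish, so that protodesilylation by the acid co-catalyst competes. The fallback iodinates before acylation and sets out from phenol 4. NIS (1.0 equiv, CH2Cl2, −40 °C, no acid) should iodinate ortho to the free hydroxyl, the two ortho positions being equivalent, to give 3,5-bis(tert-butyldimethylsilyloxy)-2-iodo-4-methoxyphenol F5. Pivaloylation (PivCl, Et3N, DMAP, CH2Cl2) returns to the route at iodide 6.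

Step 9. The hemiketal may lose water only under acid strong enough to cleave or shift the aryl prenyl ether. In that case the prenyl group is introduced after ring closure; the fallback sets out from 4-bromophenol 7 and returns at target 19.
- Benzylation (benzyl bromide, K2CO3, acetone) gives 1-(benzyloxy)-4-bromobenzene F6.
- Magnesium insertion gives 4-(benzyloxy)phenylmagnesium bromide F7, which with Weinreb amide 12 gives 1-[4-(benzyloxy)phenyl]-2-methoxyethanone F8.
- Carbonylative coupling with 6 and 15 under the conditions of step 8 gives 2-{3-[4-(benzyloxy)phenyl]-2-methoxy-3-oxopropanoyl}-3,5-bis(tert-butyldimethylsilyloxy)-4-methoxyphenyl pivalate F9.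
- Buffered Bu4NF gives 2-{3-[4-(benzyloxy)phenyl]-2-methoxy-3-oxopropanoyl}-3,5-dihydroxy-4-methoxyphenyl pivalate F10, closed without isolation in AcOH with H2SO4 (cat.) at 80 °C to 2-[4-(benzyloxy)phenyl]-7-hydroxy-3,8-dimethoxy-4-oxo-4H-chromen-5-yl pivalate F11.
- Pivaloylation of the 7-hydroxyl gives 2-[4-(benzyloxy)phenyl]-3,8-dimethoxy-4-oxo-4H-chromene-5,7-diyl dipivalate F12.
- Hydrogenolysis (H2, palladium on carbon, EtOAc) gives 2-(4-hydroxyphenyl)-3,8-dimethoxy-4-oxo-4H-chromene-5,7-diyl dipivalate F13.
- Prenylation with 8 (K2CO3, acetone) gives 3,8-dimethoxy-2-[4-(3-methylbut-2-enyloxy)phenyl]-4-oxo-4H-chromene-5,7-diyl dipivalate F14.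
- K2CO3 in MeOH cleaves both pivalates and returns to the route at target 19.

**Further compounds**

F1 | step 8 | [2,4-bis(tert-butyldimethylsilyloxy)-3-methoxy-6-(pivaloyloxy)phenyl]magnesium chloride | COc1c(O[Si](C)(C)C(C)(C)C)cc(OC(=O)C(C)(C)C)c([Mg]Cl)c1O[Si](C)(C)C(C)(C)C
F2 | step 8 | 3,5-bis(tert-butyldimethylsilyloxy)-2-formyl-4-methoxyphenyl pivalate | COc1c(O[Si](C)(C)C(C)(C)C)cc(OC(=O)C(C)(C)C)c(C=O)c1O[Si](C)(C)C(C)(C)C
F3 | step 8 | lithium (Z)-enolate of 2-methoxy-1-[4-(3-methylbut-2-enyloxy)phenyl]ethanone | CO/C=C(\O[Li])c1ccc(OCC=C(C)C)cc1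
F4 | step 8 | 3,5-bis(tert-butyldimethylsilyloxy)-2-{1-hydroxy-2-methoxy-3-[4-(3-methylbut-2-enyloxy)phenyl]-3-oxopropyl}-4-methoxyphenyl pivalate (diastereomer mixture, racemic) | COc1c(O[Si](C)(C)C(C)(C)C)cc(OC(=O)C(C)(C)C)c(C(O)C(OC)C(=O)c2ccc(OCC=C(C)C)cc2)c1O[Si](C)(C)C(C)(C)C
F5 | step 4 | 3,5-bis(tert-butyldimethylsilyloxy)-2-iodo-4-methoxyphenol | COc1c(O[Si](C)(C)C(C)(C)C)cc(O)c(I)c1O[Si](C)(C)C(C)(C)C
F6 | step 9 | 1-(benzyloxy)-4-bromobenzene | Brc1ccc(OCc2ccccc2)cc1
F7 | step 9 | 4-(benzyloxy)phenylmagnesium bromide | Br[Mg]c1ccc(OCc2ccccc2)cc1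
F8 | step 9 | 1-[4-(benzyloxy)phenyl]-2-methoxyethanone | COCC(=O)c1ccc(OCc2ccccc2)cc1
F9 | step 9 | 2-{3-[4-(benzyloxy)phenyl]-2-methoxy-3-oxopropanoyl}-3,5-bis(tert-butyldimethylsilyloxy)-4-methoxyphenyl pivalate (racemic) | COc1c(O[Si](C)(C)C(C)(C)C)cc(OC(=O)C(C)(C)C)c(C(=O)C(OC)C(=O)c2ccc(OCc3ccccc3)cc2)c1O[Si](C)(C)C(C)(C)C
F10 | step 9 | 2-{3-[4-(benzyloxy)phenyl]-2-methoxy-3-oxopropanoyl}-3,5-dihydroxy-4-methoxyphenyl pivalate (racemic) | COc1c(O)cc(OC(=O)C(C)(C)C)c(C(=O)C(OC)C(=O)c2ccc(OCc3ccccc3)cc2)c1O
F11 | step 9 | 2-[4-(benzyloxy)phenyl]-7-hydroxy-3,8-dimethoxy-4-oxo-4H-chromen-5-yl pivalate | COc1c(-c2ccc(OCc3ccccc3)cc2)oc2c(OC)c(O)cc(OC(=O)C(C)(C)C)c2c1=O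
F12 | step 9 | 2-[4-(benzyloxy)phenyl]-3,8-dimethoxy-4-oxo-4H-chromene-5,7-diyl dipivalate | COc1c(-c2ccc(OCc3ccccc3)cc2)oc2c(OC)c(OC(=O)C(C)(C)C)cc(OC(=O)C(C)(C)C)c2c1=O
F13 | step 9 | 2-(4-hydroxyphenyl)-3,8-dimethoxy-4-oxo-4H-chromene-5,7-diyl dipivalate | COc1c(-c2ccc(O)cc2)oc2c(OC)c(OC(=O)C(C)(C)C)cc(OC(=O)C(C)(C)C)c2c1=O
F14 | step 9 | 3,8-dimethoxy-2-[4-(3-methylbut-2-enyloxy)phenyl]-4-oxo-4H-chromene-5,7-diyl dipivalate | COc1c(-c2ccc(OCC=C(C)C)cc2)oc2c(OC)c(OC(=O)C(C)(C)C)cc(OC(=O)C(C)(C)C)c2c1=O
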